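## Structural features

Mollicellin A is an achiral, tetracyclic depsidone. Ring A is a benzene with the lactone carbonyl on A-C1, the diaryl ether oxygen on A-C2, a formyl group on A-C3, a hydroxyl on A-C4, hydrogen on A-C5 and a methyl on A-C6, which is the pattern of 3-formylorsellinic acid. Ring B is the benzo ring (C4a to C8a) of a 2,2-dimethylchroman-4-one with pyran oxygen O1, gem-dimethyl carbon C2, methylene C3, ketone C4 and a methyl on C5. The two arenes are joined twice, by the ester from the A-C1 carbonyl to the oxygen on C7 and by the ether from the A-C2 oxygen to C6, and these two links close the central seven-membered dioxepinone. There is no stereocentre, so every problem is one of regiochemistry on two pentasubstituted arenes. The fragile parts are the aryl ester (open to nucleophiles and, because C7 is para to the ketone, to base-induced Smiles-type aryl migration), the chelated ortho-hydroxy aldehyde, and the beta-aryloxy ketone of the pyranone. The real difficulty is the diaryl ether, flanked by four ortho substituents, and the correct placement of a heteroatom on C6 of ring B. The key step uses the fact that C4 hangs on C4a between C8a–O1 and C5–CH3. This is the ortho-hydroxy carbonyl pattern of 2,4-dihydroxy-6-methylbenzaldehyde, so the formyl carbon can become C4, the 2-hydroxyl O1 and the 4-hydroxyl the C7 oxygen, and only the C2/C3 unit with its two methyls, a 2-methylpropene, has to be added.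

## Logic of the disconnections

**19 from 18.** The O–CH2 bond of a benzyl ether on the A-C4 oxygen is added in the backward direction. The reason is that a free A-C4 hydroxyl would acylate a second molecule during ester formation and would give a dianion in the copper step. Nothing is gained in skeleton; the gain is safety in the two preceding steps. The forward step must cleave this ether without touching the lactone, the aldehyde or the ketone; chelation of a boron Lewis acid by the neighbouring formyl oxygen should make that possible at low temperature.

**18 from 17.** The bond between the A-C2 oxygen and C6 of ring B is cut, which opens the seven-membered ring and leaves a free A-C2 hydroxyl and a C6–Br bond. Cutting here lets the most hindered bond form intramolecularly, with the ester as tether, and only the seven-membered ring is geometrically possible. The tetracycle becomes two arenes held by one ester. The forward coupling must be faster than cleavage or migration of the aryl ester under base.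

**17 from 10 and 15.** The ester C(=O)–O bond is cut. This is the most convergent cut and gives two halves of similar size, each with all its substituents in place. The forward step must acylate a hindered, weakly nucleophilic phenol with a 2,6-disubstituted benzoic acid that keeps its ortho hydroxyl free, and should do so without base.

**10 from 9.** The O–benzyl bond on the C7 oxygen is added backwards, because this oxygen must stay inert while the pyran ring is built and oxidised. The forward removal must leave the C6–Br bond intact, which excludes hydrogenolysis.

**9 from 8.** The C4 carbonyl is traced back to a C4–H carrying a methoxy group, so no skeletal bond is cut. This is done because 8 is the direct product of the ring-forming step and already has C4 attached to oxygen. The forward step must take the benzylic hydride from C4 in preference to the O–CH2Ph and C5–CH3 positions.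

**8 from 3, 4 and 5.** The C4–C3 and O1–C2 bonds are cut together and the whole pyran ring disappears. C2, C3 and the two methyls return to 4, the methoxy carbon to 5, and C4 becomes the formyl carbon of 3. The cut uses an ortho relationship that is already present, so the ring-fusion position needs no control. The bicycle is reduced to a monocyclic benzaldehyde two steps from a commercial compound. The forward step needs Markovnikov orientation of the alkene and a product ether that survives the acid. The new stereocentre needs no control because it is erased in the next step.

**3 from 2.** The C–Br bond on the carbon that becomes C6 is cut. It is placed here and not after ring formation because in 2 this carbon is para to the only free hydroxyl, the strongest director. Once the ring is formed and the C7 oxygen is freed, both open carbons are ortho to that oxygen. The bromine also blocks the most nucleophilic ring carbon during the acid-catalysed key step. The forward step must stop at one bromine, and all later steps must tolerate an aryl bromide.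

**2 from 1.** The O–benzyl bond on the 4-oxygen is cut. The 2-hydroxyl must be free for the cycloaddition, while the 4-hydroxyl must not be alkylated by the alkene or ionise to a para-quinone methide. The forward step must alkylate one hydroxyl only; the hydrogen bond of the 2-hydroxyl to the formyl group should ensure this.

**15 from 14.** The acid is traced back to its methyl ester, so that the carboxyl group is protected during formylation and benzylation and the starting arene is commercial. The forward hydrolysis of a doubly ortho-substituted ester must not lead to decarboxylation.

**14 from 13.** The O–benzyl bond on the A-C4 oxygen is cut. The forward step must choose the A-C4 hydroxyl over the A-C2 hydroxyl, which lies between the ester and the formyl group and is the more shielded.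

**13 from 11.** The bond between A-C3 and the formyl carbon is cut. This puts the regiochemical decision for the formyl group on a simple commercial arene, at the carbon between two hydroxyls where a chelating Lewis acid can direct. The forward step must prefer A-C3 over A-C5.

## Other disconnections considered

**Alternative 1:** The cut removes ring A as an arene. The ester bond and the A-C1 to A-C6 bond are both disconnected, so that the ring-A carbons come from a linear tetraketide masked as the diketo-dioxinone A1.

- **Forward key step.** A1 would be heated with the ring-B bromophenol, which is 10 of the chosen route. Cycloreversion would unmask an acylketene, the C7 hydroxyl would add to it to give the aryl 3,5,7-trioxooctanoate A2, and mild base followed by acid would fold A2 by a C2-to-C7 aldol condensation into the bromo depside A3, an orsellinate ester.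
- **In its favour.** The hindered ester is formed by ketene capture under neutral conditions, with no hindered benzoic acid to hydrolyse, activate or lose by decarboxylation. On the formation of the ester bond this is the equal of steps 8 and 9 and probably the better.
- **Against it here.** A3 has no formyl group, so formylation must be done late on a depside with two free ring-A hydroxyls, where A-C3 and A-C5 are both activated and the sensitive aryl ester is already present. In A2 the enol oxygen at C5 can attack the ester carbonyl and expel the acidic ring-B aryloxide, a pyrone-forming path that competes with the aldol fold. A1 needs two to three steps of its own.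
- **Comparison.** Structurally A3 is 17 without formyl and benzyl groups and would enter the same Ullmann closure. Mechanistically a pericyclic ketene release and an aldol aromatisation replace an electrophilic formylation and a mixed-anhydride acylation. In step count the two are about equal, and alternative 1 would be shorter by the two benzyl operations on ring A if the copper step accepted a free resorcinol. The chosen plan settles the position of the formyl group on a simple arene in step 6. Alternative 1 does not touch the pyran ring, so it competes with steps 6 to 9 only and still needs 10 from steps 1 to 5.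

**Alternative 2:** The cut is the carbon–carbon bond between A-C1 and the lactone carbonyl. The precursor A4 already holds the diaryl ether. Its ring A carries iodine on A-C1, a dioxolane-protected formyl group and a methoxymethyl ether; its ring B carries the future carbonyl carbon as a phenyl carbonate on the C7 oxygen and the ketone as a dioxolane.

- **Forward key step.** An alkyllithium at low temperature would exchange the iodine, and the aryllithium would attack the carbonate intramolecularly (a Parham-type cyclisation), expelling the aryloxide and closing the seven-membered lactone to the fully protected depsidone A5. One acidic step would then remove all three protecting groups.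
- **In its favour.** No hindered benzoic acid is needed, and the ring closure is fast, intramolecular and free of base-induced aryl migration. On the closure of the seven-membered ring this is the equal or the better of step 10, and the final deprotection is as short as step 11.
- **Against it here.** The diaryl ether with four ortho substituents must be made first and intermolecularly, which is harder than the tethered coupling of step 10. Ring B needs two differentiated oxygens on C6 and C7 instead of one oxygen and one bromine. The C4 ketone, a vinylogous ester flanked by the C5 methyl, is a poor substrate for ketalisation. The alkyllithium may add to the carbonate before the exchange, and the aryllithium may be quenched by the benzylic protons of the neighbouring methyl.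
- **Comparison.** Structurally A5 is 18 with three protecting groups in place of one. Mechanistically an anionic acyl substitution at low temperature replaces a copper-mediated C–O coupling at 90 °C. In step economy the alternative is longer, because of the iodination, the carbonate, two ketalisations and a separate ether synthesis. The pyran ring of A4 could still be made by the key step of the chosen plan.

**Alternative 3:** The cut goes through ring A itself. The A-C1 to A-C6 and A-C3 to A-C4 bonds are disconnected, which leaves the seven-membered ring intact as the ring-B-fused methyl-dioxepinone A6 (C4 ketone as dioxolane) and a four-carbon acceptor, methyl crotonate A7.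

- **Forward key step.** The lithium dienolate of A6 would add through its alpha-carbon to A7 (Michael addition) and the gamma-carbon would then condense with the ester (Claisen condensation). This would give the tetrahydro depsidone A8, racemic at A-C6, with ring A at the cyclohexenone level.
- **In its favour.** No diaryl ether coupling is needed, because both ring-B oxygens are attached to an acyclic four-carbon unit before ring A exists. On the ether link this is better than step 10, and two carbon–carbon bonds and a ring are formed in one operation.
- **Against it here.** A8 must lose two hydrogens to become the arene and it lacks the formyl group, so an oxidation and a late formylation with the same A-C3 against A-C5 question must follow. The dioxolane must also be removed, and its installation on the hindered C4 ketone is doubtful. The dienolate of A6 is the enolate of an aryl ester and can expel the C7 aryloxide to a ketene. The construction of A6 must decide which ring-B oxygen becomes the ester and which the enol ether. The stereocentre that the Michael step creates is destroyed again.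
- **Comparison.** Structurally A8 keeps the dioxepinone that the chosen plan closes last. Mechanistically ring A is built by anionic annulation and then aromatised, whereas the chosen plan buys it as an arene. In step economy the alternative needs oxidation, formylation and deprotection after its key step and a ring-B diol before it, which should make it longer than steps 6 to 11. As in alternative 2, ring B would still be best made by the cycloaddition of step 3.

Key step: step 3

Assumption: 2-methylpropene (boiling point about −7 °C) is used as a condensed liquid in a sealed pressure tube.

## Steps

**Step 1**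
Reactants: 1 2,4-dihydroxy-6-methylbenzaldehyde
Product: 2 4-(benzyloxy)-2-hydroxy-6-methylbenzaldehyde
Conditions: BnBr (1.05 equiv), KHCO3 (1.5 equiv), DMF, rt to 40 °C
Reagents that add atoms: benzyl bromide, BrCc1ccccc1
Why: Williamson ether synthesis; the 2-hydroxyl is held in a hydrogen bond to the formyl oxygen and is not deprotonated by the weak base, so only the 4-hydroxyl should be alkylated.

**Step 2**
Reactants: 2 4-(benzyloxy)-2-hydroxy-6-methylbenzaldehyde
Product: 3 4-(benzyloxy)-3-bromo-6-hydroxy-2-methylbenzaldehyde
Conditions: NBS (1.0 equiv), MeCN, 0 °C to rt
Reagents that add atoms: N-bromosuccinimide, O=C1CCC(=O)N1Br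
Why: Electrophilic aromatic bromination; the free hydroxyl directs para, to the carbon between the benzyloxy and methyl groups, whereas the other open carbon lies between two oxygens and is only ortho-activated. Substitution para to the hydroxyl is the normal course for 2-hydroxy-4-alkoxybenzaldehydes, and orcinol ethers are brominated next to the methyl group.

**Step 3**
Reactants: 3 4-(benzyloxy)-3-bromo-6-hydroxy-2-methylbenzaldehyde; 4 2-methylpropene; 5 trimethyl orthoformate
Product: 8 7-(benzyloxy)-6-bromo-4-methoxy-2,2,5-trimethylchromane (racemic), via dimethyl acetal 6 (not isolated), via O-methyl ortho-quinone methide 7 (not isolated)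
Conditions: 5 (3 equiv), Sc(OTf)3 (10 mol %), CH2Cl2, 0 °C; then 4 (10 equiv, condensed), sealed tube, 0 °C to rt; Et3N quench
Reagents that add atoms: none
Why: Sc(OTf)3 and 5 should convert the hindered aldehyde of 3 into acetal 6, which loses methanol to an oxocarbenium ion, the protonated form of O-methyl ortho-quinone methide 7, stabilised by the para benzyloxy group. The CH2 terminus of 4 bonds to the methide carbon (C4–C3) so that positive charge develops on the tertiary carbon, which the phenol oxygen captures (O1–C2). This is an inverse-electron-demand oxa-[4+2] cycloaddition (hetero-Diels–Alder reaction), concerted but asynchronous or stepwise, and the closest known reaction type is the acid-catalysed three-component chroman synthesis from salicylaldehydes, orthoformates and alkenes. The pyran ring closes as a six-membered ring in which the exocyclic carbon, C4a, C8a and the phenol oxygen supply four atoms and the alkene two. The only new stereocentre, C4, forms without any controlling element, so 8 is racemic, which does not matter because C4 becomes a carbonyl carbon in step 4. The step needs Markovnikov orientation of the alkene, which the tertiary cation secures, and ring fusion at the carbon between OH and CH3, which the position of the formyl group fixes. The bromine para to the phenol blocks the most nucleophilic ring carbon against Friedel–Crafts attack by the oxocarbenium ion and should make the product ether less prone to re-ionisation.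

**Step 4**
Reactants: 8 7-(benzyloxy)-6-bromo-4-methoxy-2,2,5-trimethylchromane
Product: 9 7-(benzyloxy)-6-bromo-2,2,5-trimethylchroman-4-one
Conditions: DDQ (1.5 equiv), CH2Cl2–H2O (10:1), rt
Reagents that add atoms: water, O
Why: Oxidative cleavage of an electron-rich benzylic ether, as in the removal of dimethoxybenzyl ethers: DDQ takes the hydride from C4, whose cation is stabilised by O1 and the para benzyloxy group, water adds and methanol is lost to leave the ketone. The plain benzyl ether, the aryl bromide and the C5 methyl should not react, and C2 is quaternary so no chromone can form.

**Step 5**
Reactants: 9 7-(benzyloxy)-6-bromo-2,2,5-trimethylchroman-4-one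
Product: 10 6-bromo-7-hydroxy-2,2,5-trimethylchroman-4-one
Conditions: BCl3 (2.5 equiv), pentamethylbenzene (3 equiv), CH2Cl2, −78 to −20 °C
Reagents that add atoms: none
Why: Lewis-acid debenzylation with a non-basic cation scavenger; BCl3 activates the aryl benzyl ether and pentamethylbenzene takes up the benzyl cation, so the C–Br bond, which hydrogenolysis would endanger, and the ketone are left alone. The pyranone, whose ring oxygen is deactivated by conjugation with the ketone, should survive at low temperature.

**Step 6**
Reactants: 11 methyl orsellinate (methyl 2,4-dihydroxy-6-methylbenzoate)
Product: 13 methyl 3-formyl-2,4-dihydroxy-6-methylbenzoate, via alpha-chloro ether 12 (not isolated)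
Conditions: Cl2CHOMe (1.3 equiv), TiCl4 (3.5 equiv), CH2Cl2, 0 °C; then 1 M HCl
Reagents that add atoms: dichloromethyl methyl ether, COC(Cl)Cl; water, O
Why: Rieche formylation; TiCl4 bound to the phenol and ester oxygens should deliver the electrophile to A-C3, the carbon flanked by both hydroxyls, which is the position that chelated 2,4-dihydroxybenzoates take in Gattermann-type formylations. Aqueous work-up hydrolyses 12 to the aldehyde.

**Step 7**
Reactants: 13 methyl 3-formyl-2,4-dihydroxy-6-methylbenzoate
Product: 14 methyl 4-(benzyloxy)-3-formyl-2-hydroxy-6-methylbenzoate
Conditions: BnBr (1.05 equiv), K2CO3 (1.1 equiv), DMF, rt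
Reagents that add atoms: benzyl bromide, BrCc1ccccc1
Why: Williamson ether synthesis; the 2-hydroxyl sits between the ester and the formyl group and is hydrogen-bonded to the ester carbonyl, so the more accessible 4-hydroxyl should be alkylated.

**Step 8**
Reactants: 14 methyl 4-(benzyloxy)-3-formyl-2-hydroxy-6-methylbenzoate
Product: 15 4-(benzyloxy)-3-formyl-2-hydroxy-6-methylbenzoic acid
Conditions: KOH (6 equiv), DMSO–H2O, 60 °C; then 1 M HCl, 0 °C
Reagents that add atoms: potassium hydroxide, [K+].[OH-]
Why: Saponification of a hindered ester by poorly solvated hydroxide; the ortho phenoxide protects the non-enolisable aldehyde from the Cannizzaro reaction. Cold acidification should avoid decarboxylation, which the electron-withdrawing formyl group also disfavours.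

**Step 9**
Reactants: 15 4-(benzyloxy)-3-formyl-2-hydroxy-6-methylbenzoic acid; 10 6-bromo-7-hydroxy-2,2,5-trimethylchroman-4-one
Product: 17 6-bromo-2,2,5-trimethyl-4-oxochroman-7-yl 4-(benzyloxy)-3-formyl-2-hydroxy-6-methylbenzoate, via mixed trifluoroacetic anhydride 16 (not isolated)
Conditions: TFAA (3 equiv), toluene, 0 °C to rt
Reagents that add atoms: none
Why: Mixed-anhydride esterification as used for depsides; 16 reacts as an acylium-like electrophile stabilised by the ortho and para oxygens, which suits a 2,6-disubstituted acid, and the acidic medium excludes base-induced aryl migration. The chelated 2-hydroxyl between two carbonyl groups should not compete, and the benzyl ether prevents self-acylation at the A-C4 oxygen.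

**Step 10**
Reactants: 17 6-bromo-2,2,5-trimethyl-4-oxochroman-7-yl 4-(benzyloxy)-3-formyl-2-hydroxy-6-methylbenzoate
Product: 18 O-benzylmollicellin A (the A-C4 benzyl ether of the target)
Conditions: CuI (20 mol %), N,N-dimethylglycine (40 mol %), Cs2CO3 (2 equiv), 1,4-dioxane (0.02 M), 90 °C
Reagents that add atoms: none
Why: Intramolecular Ullmann diaryl ether synthesis; the monovalent copper phenoxide of the A-C2 oxygen is held next to the C6–Br bond by the ester tether, and only the seven-membered ring can form. The amino acid ligand allows a moderate temperature, and the weakly polar solvent should disfavour Smiles-type migration and ester cleavage.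

**Step 11**
Reactants: 18 O-benzylmollicellin A
Product: 19 mollicellin A
Conditions: BCl3 (3 equiv), pentamethylbenzene (3 equiv), CH2Cl2, −78 °C; aqueous NaHCO3 work-up
Reagents that add atoms: none
Why: Chelation-assisted Lewis-acid debenzylation; BCl3 held by the formyl oxygen cleaves the neighbouring benzyl ether at low temperature, and pentamethylbenzene traps the benzyl cation. The lactone, the ketone and the aldehyde carry no group that BCl3 removes under these conditions.

## Compound list

1 | 2,4-dihydroxy-6-methylbenzaldehyde | Cc1cc(O)cc(O)c1C=O | starting material
2 | 4-(benzyloxy)-2-hydroxy-6-methylbenzaldehyde | Cc1cc(OCc2ccccc2)cc(O)c1C=O | intermediate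
3 | 4-(benzyloxy)-3-bromo-6-hydroxy-2-methylbenzaldehyde | Cc1c(Br)c(OCc2ccccc2)cc(O)c1C=O | intermediate
4 | 2-methylpropene | CC(C)=C | starting material
5 | trimethyl orthoformate | COC(OC)OC | starting material
6 | 5-(benzyloxy)-4-bromo-2-(dimethoxymethyl)-3-methylphenol | COC(OC)c1c(C)c(Br)c(OCc2ccccc2)cc1O | intermediate (not isolated)
7 | 3-(benzyloxy)-4-bromo-6-(methoxymethylidene)-5-methylcyclohexa-2,4-dien-1-one | COC=C1C(=O)C=C(OCc2ccccc2)C(Br)=C1C | intermediate (not isolated)
8 | 7-(benzyloxy)-6-bromo-4-methoxy-2,2,5-trimethylchromane (racemic, the 4S enantiomer drawn) | CO[C@H]1CC(C)(C)Oc2cc(OCc3ccccc3)c(Br)c(C)c21 | intermediate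
9 | 7-(benzyloxy)-6-bromo-2,2,5-trimethylchroman-4-one | Cc1c(Br)c(OCc2ccccc2)cc2OC(C)(C)CC(=O)c12 | intermediate
10 | 6-bromo-7-hydroxy-2,2,5-trimethylchroman-4-one | Cc1c(Br)c(O)cc2OC(C)(C)CC(=O)c12 | intermediate
11 | methyl orsellinate (methyl 2,4-dihydroxy-6-methylbenzoate) | COC(=O)c1c(C)cc(O)cc1O | starting material
12 | methyl 3-[chloro(methoxy)methyl]-2,4-dihydroxy-6-methylbenzoate (racemic, held as its TiCl4 complex) | COC(Cl)c1c(O)cc(C)c(C(=O)OC)c1O | intermediate (not isolated)
13 | methyl 3-formyl-2,4-dihydroxy-6-methylbenzoate | COC(=O)c1c(C)cc(O)c(C=O)c1O | intermediate
14 | methyl 4-(benzyloxy)-3-formyl-2-hydroxy-6-methylbenzoate | COC(=O)c1c(C)cc(OCc2ccccc2)c(C=O)c1O | intermediate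
15 | 4-(benzyloxy)-3-formyl-2-hydroxy-6-methylbenzoic acid | Cc1cc(OCc2ccccc2)c(C=O)c(O)c1C(=O)O | intermediate
16 | 4-(benzyloxy)-3-formyl-2-hydroxy-6-methylbenzoic trifluoroacetic anhydride | Cc1cc(OCc2ccccc2)c(C=O)c(O)c1C(=O)OC(=O)C(F)(F)F | intermediate (not isolated)
17 | 6-bromo-2,2,5-trimethyl-4-oxochroman-7-yl 4-(benzyloxy)-3-formyl-2-hydroxy-6-methylbenzoate | Cc1cc(OCc2ccccc2)c(C=O)c(O)c1C(=O)Oc1cc2OC(C)(C)CC(=O)c2c(C)c1Br | intermediate
18 | O-benzylmollicellin A (A-C4 benzyl ether of the target) | Cc1cc(OCc2ccccc2)c(C=O)c2c1C(=O)Oc1cc3c(c(C)c1O2)C(=O)CC(C)(C)O3 | intermediate
19 | mollicellin A | Cc1cc(O)c(C=O)c2c1C(=O)Oc1cc3c(c(C)c1O2)C(=O)CC(C)(C)O3 | target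

## Step count and least certain steps

Total step count: 11. Longest linear sequence: 8 steps (steps 1, 2, 3, 4, 5, 9, 10 and 11, from 1); the ring-A branch (steps 6, 7 and 8) joins at step 9.

**Step 3 (key step).**
- Risk: the Lewis acid may re-ionise the benzylic methyl ether of 8, which would then lose a proton to give the 2H-chromene or attack another arene. The hindered oxocarbenium ion may also be captured too slowly by a volatile alkene, so that acetal 6 accumulates.
- Fallback, from 3 to 9: the same two bonds are made one after the other.
  - Addition of 2-methylallylmagnesium chloride (CH2=C(CH3)CH2MgCl, 2.5 equiv, THF, 0 °C) to the aldehyde of 3 should give 1-[4-(benzyloxy)-3-bromo-6-hydroxy-2-methylphenyl]-3-methylbut-3-en-1-ol F1, forming the C4–C3 bond.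
  - MnO2 in CH2Cl2 should oxidise the benzylic alcohol to 1-[4-(benzyloxy)-3-bromo-6-hydroxy-2-methylphenyl]-3-methylbut-3-en-1-one F2.
  - DBU in THF should move the double bond into conjugation, giving 1-[4-(benzyloxy)-3-bromo-6-hydroxy-2-methylphenyl]-3-methylbut-2-en-1-one F3, whose phenoxide closes the pyranone by oxa-Michael addition (O1–C2 bond) to 9.
  - The detour leaves the route at 3, bypasses 8 and step 4, and returns at 9.

**Step 10.**
- Risk: base may induce migration of ring B from the ester oxygen to the A-C2 oxygen (Smiles rearrangement, favoured by the ketone para to C7), or carbonate may cleave the aryl ester before the slow coupling of an electron-poor, chelated phenoxide with a doubly ortho-substituted bromide. Loss of bromine by reduction is a further possibility.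
- Fallback, from 9 and 14 to 19: the order of the two links is reversed, so that no aryl ester is present in the copper step.
  - A classical intermolecular Ullmann coupling of 9 with the phenol of 14 (Cu2O, K2CO3, pyridine, reflux) should give methyl 4-(benzyloxy)-2-{[7-(benzyloxy)-2,2,5-trimethyl-4-oxochroman-6-yl]oxy}-3-formyl-6-methylbenzoate F4.
  - BCl3 with pentamethylbenzene should remove both benzyl groups to give methyl 3-formyl-4-hydroxy-2-[(7-hydroxy-2,2,5-trimethyl-4-oxochroman-6-yl)oxy]-6-methylbenzoate F5.
  - KOH in aqueous DMSO should hydrolyse the ester to 3-formyl-4-hydroxy-2-[(7-hydroxy-2,2,5-trimethyl-4-oxochroman-6-yl)oxy]-6-methylbenzoic acid F6.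
  - Lactonisation onto the C7 hydroxyl with TFAA under dilution, the usual last step of depsidone syntheses, should give 19.
  - The coupling of two doubly ortho-substituted partners is expected to be slow, which is why this order is the fallback and not the plan.

**Step 9.**
- Risk: the electron-poor phenol 10 may be trifluoroacetylated instead of aroylated, the reaction may be slow because both partners are hindered, and a second molecule of 15 may be acylated at its 2-hydroxyl.
- Fallback, from 15 and 10 to 17: the 2-hydroxyl is masked and the acid is activated as its chloride.
  - Ac2O and pyridine should give 2-acetoxy-4-(benzyloxy)-3-formyl-6-methylbenzoic acid F7.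
  - Oxalyl chloride with catalytic DMF should give 2-acetoxy-4-(benzyloxy)-3-formyl-6-methylbenzoyl chloride F8.
  - Reaction of F8 with 10, Et3N and DMAP in CH2Cl2 should give 6-bromo-2,2,5-trimethyl-4-oxochroman-7-yl 2-acetoxy-4-(benzyloxy)-3-formyl-6-methylbenzoate F9.
  - Acid-catalysed methanolysis (HCl, MeOH, rt) should remove the unhindered acetate while the doubly ortho-substituted depside ester resists, returning to the route at 17.

**Step 6.**
- Risk: formylation may occur at A-C5, para to the chelated 2-hydroxyl, or twice, because both open ring carbons are activated by two oxygens.
- Fallback, from 11 to 14: the two hydroxyls are differentiated first.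
  - BnBr and K2CO3 should give methyl 4-(benzyloxy)-2-hydroxy-6-methylbenzoate F10.
  - A Casnati–Skattebøl ortho-formylation (MgCl2, Et3N, paraformaldehyde, MeCN, reflux) then delivers formaldehyde through the magnesium-bound phenoxide only to a carbon ortho to the one free hydroxyl, and A-C3 is the only such carbon that is open.
  - The detour bypasses 13 and returns at 14.

**Step 2.**
- Risk: bromination may occur at the carbon between the two oxygens, or twice.
- Fallback, from 2 to 9: the halogen is introduced after the ring is built.
  - 2 is taken through the conditions of step 3 to 7-(benzyloxy)-4-methoxy-2,2,5-trimethylchromane F11 (racemic).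
  - DDQ in wet CH2Cl2 should give 7-(benzyloxy)-2,2,5-trimethylchroman-4-one F12.
  - NBS in MeCN should brominate F12 at C6, which is para to the pyran oxygen, ortho to the benzyloxy group and next to the methyl, whereas C8 is only ortho-activated and lies between two ether oxygens. This returns to the route at 9.

## Further compounds

F1 | step 3 | 1-[4-(benzyloxy)-3-bromo-6-hydroxy-2-methylphenyl]-3-methylbut-3-en-1-ol (racemic, one enantiomer drawn) | CC(=C)C[C@@H](O)c1c(C)c(Br)c(OCc2ccccc2)cc1O
F2 | step 3 | 1-[4-(benzyloxy)-3-bromo-6-hydroxy-2-methylphenyl]-3-methylbut-3-en-1-one | CC(=C)CC(=O)c1c(C)c(Br)c(OCc2ccccc2)cc1O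
F3 | step 3 | 1-[4-(benzyloxy)-3-bromo-6-hydroxy-2-methylphenyl]-3-methylbut-2-en-1-one | CC(C)=CC(=O)c1c(C)c(Br)c(OCc2ccccc2)cc1O
F4 | step 10 | methyl 4-(benzyloxy)-2-{[7-(benzyloxy)-2,2,5-trimethyl-4-oxochroman-6-yl]oxy}-3-formyl-6-methylbenzoate | COC(=O)c1c(C)cc(OCc2ccccc2)c(C=O)c1Oc1c(C)c2C(=O)CC(C)(C)Oc2cc1OCc1ccccc1
F5 | step 10 | methyl 3-formyl-4-hydroxy-2-[(7-hydroxy-2,2,5-trimethyl-4-oxochroman-6-yl)oxy]-6-methylbenzoate | COC(=O)c1c(C)cc(O)c(C=O)c1Oc1c(C)c2C(=O)CC(C)(C)Oc2cc1O
F6 | step 10 | 3-formyl-4-hydroxy-2-[(7-hydroxy-2,2,5-trimethyl-4-oxochroman-6-yl)oxy]-6-methylbenzoic acid | OC(=O)c1c(C)cc(O)c(C=O)c1Oc1c(C)c2C(=O)CC(C)(C)Oc2cc1O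
F7 | step 9 | 2-acetoxy-4-(benzyloxy)-3-formyl-6-methylbenzoic acid | CC(=O)Oc1c(C=O)c(OCc2ccccc2)cc(C)c1C(=O)O
F8 | step 9 | 2-acetoxy-4-(benzyloxy)-3-formyl-6-methylbenzoyl chloride | CC(=O)Oc1c(C=O)c(OCc2ccccc2)cc(C)c1C(Cl)=O
F9 | step 9 | 6-bromo-2,2,5-trimethyl-4-oxochroman-7-yl 2-acetoxy-4-(benzyloxy)-3-formyl-6-methylbenzoate | CC(=O)Oc1c(C=O)c(OCc2ccccc2)cc(C)c1C(=O)Oc1cc2OC(C)(C)CC(=O)c2c(C)c1Br
F10 | step 6 | methyl 4-(benzyloxy)-2-hydroxy-6-methylbenzoate | COC(=O)c1c(C)cc(OCc2ccccc2)cc1O
F11 | step 2 | 7-(benzyloxy)-4-methoxy-2,2,5-trimethylchromane (racemic, one enantiomer drawn) | CO[C@H]1CC(C)(C)Oc2cc(OCc3ccccc3)cc(C)c21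
F12 | step 2 | 7-(benzyloxy)-2,2,5-trimethylchroman-4-one | Cc1cc(OCc2ccccc2)cc2OC(C)(C)CC(=O)c12
A1 | alternative 1 | 6-(2,4-dioxopentyl)-2,2-dimethyl-1,3-dioxin-4-one (diketo-dioxinone) | CC(=O)CC(=O)CC1=CC(=O)OC(C)(C)O1
A2 | alternative 1 | 6-bromo-2,2,5-trimethyl-4-oxochroman-7-yl 3,5,7-trioxooctanoate | CC(=O)CC(=O)CC(=O)CC(=O)Oc1cc2OC(C)(C)CC(=O)c2c(C)c1Br
A3 | alternative 1 | 6-bromo-2,2,5-trimethyl-4-oxochroman-7-yl orsellinate (bromo depside) | Cc1cc(O)cc(O)c1C(=O)Oc1cc2OC(C)(C)CC(=O)c2c(C)c1Br
A4 | alternative 2 | iodo diaryl ether phenyl carbonate (ring A: 1-iodo, 3-(1,3-dioxolan-2-yl), 4-methoxymethoxy, 6-methyl; ring B: C7 phenyl carbonate, C4 dioxolane) | Cc1cc(OCOC)c(C2OCCO2)c(Oc2c(C)c3c(cc2OC(=O)Oc2ccccc2)OC(C)(C)CC32OCCO2)c1I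
A5 | alternative 2 | fully protected mollicellin A (two dioxolanes, methoxymethyl ether) | Cc1cc(OCOC)c(C2OCCO2)c2c1C(=O)Oc1cc3c(c(C)c1O2)C1(OCCO1)CC(C)(C)O3
A6 | alternative 3 | ring-B-fused methyl-dioxepinone (C4 ketone as dioxolane) | CC1=CC(=O)Oc2cc3OC(C)(C)CC4(OCCO4)c3c(C)c2O1
A7 | alternative 3 | methyl crotonate | C/C=C/C(=O)OC
A8 | alternative 3 | tetrahydro depsidone (racemic, one enantiomer drawn) | C[C@H]1CC(=O)CC2=C1C(=O)Oc1cc3OC(C)(C)CC4(OCCO4)c3c(C)c1O2
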